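The flavone is cut at the C2–C1' bond between pyranone ring C and aryl ring B, and that bond is made late from two C–H bonds. One palladium-catalysed, silver-driven dehydrogenative coupling joins 3,7,8-trimethoxychromone to pivaloyl-protected guaiacol and delivers the whole skeleton with every oxygen substituent in place. It exploits two features. The C3 methoxy group leaves C2–H as the only C–H of ring C. C1' sits para to the 4'-methoxy group, at the most electron-rich unhindered carbon of the guaiacol ester. The chromone, with rings A and C complete, comes in two operations from 1,2,3-trimethoxybenzene. Ester methanolysis ends the route.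

Key step: step 4

Assumption: flavone numbering is used (ring C: O1, C2, C3, C4; ring A: C5 to C8; ring B: primed positions). The target is achiral, so no stereocontrol is required.

Step 1
Reactants: 1 1,2,3-trimethoxybenzene; 2 methoxyacetyl chloride
Product: 4 1-(2-hydroxy-3,4-dimethoxyphenyl)-2-methoxyethanone, via trimethoxyaryl ketone 3 (not isolated)
Conditions: AlCl3 (2.5 equiv), Et2O–CH2Cl2, 0 °C to 40 °C; then ice/aq. HCl
Reagents that add atoms: none
Why: Friedel–Crafts acylation strikes C4 of 1 (para to the C1 and ortho to the C3 methoxy group, whereas C5 is activated only by the twisted central one), ether-tempered AlCl3 keeps the acyl chloride as a donor–acceptor complex so that it should acylate faster than it can ionise and shed CO, and the six-membered aluminium chelate between the new carbonyl and the neighbouring aryl methyl ether is then opened by chloride at the methyl carbon, a phenoxide being a far better leaving group than the alkoxide that cleavage of the side-chain ether would demand.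

Step 2
Reactants: 4 1-(2-hydroxy-3,4-dimethoxyphenyl)-2-methoxyethanone; 5 N,N-dimethylformamide dimethyl acetal
Product: 7 3,7,8-trimethoxychromone, via alpha-methoxy enaminone 6 (not isolated)
Conditions: 5 (3 equiv), toluene, 100 °C; evaporate; AcOH, 100 °C
Reagents that add atoms: none
Why: The formamide acetal aminomethylenates the only enolisable carbon, the CH2 between carbonyl and methoxy group, to give the push–pull enaminone that carries the future C2, and in warm acetic acid the ortho phenol adds to the protonated beta carbon and expels dimethylamine (addition–elimination, the standard enaminone route to chromones), closing ring C at O1–C2.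

Step 3
Reactants: 8 guaiacol (2-methoxyphenol)
Product: 9 2-methoxyphenyl pivalate
Conditions: PivCl (1.1 equiv), Et3N (1.3 equiv), DMAP (5 mol %), CH2Cl2, 0 °C to rt
Reagents that add atoms: pivaloyl chloride, CC(C)(C)C(=O)Cl
Why: DMAP-catalysed O-acylation of a phenol by an acid chloride is routine and has no competing site in 8.

Step 4
Reactants: 7 3,7,8-trimethoxychromone; 9 2-methoxyphenyl pivalate (10 equiv, surplus recovered)
Product: 10 2-methoxy-5-(3,7,8-trimethoxy-4-oxo-4H-chromen-2-yl)phenyl pivalate (diplotrin B 3'-O-pivalate)
Conditions: Pd(OAc)2 (15 mol %), AgOAc (3 equiv), CsOPiv (1 equiv), PivOH, 110 °C
Reagents that add atoms: none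
Why: Pd(OPiv)2 formed in the medium cleaves a C–H bond of 9 by carboxylate-assisted metalation with electrophilic character, and the aryl–palladium species adds syn across C2=C3 of 7, aryl to the beta carbon (C2) of the vinylogous ester and palladium to C3, where it is held as an enolate of the C4 carbonyl. Because the C2 hydrogen then lies anti to the metal, the carbon-bound enolate must slip to its oxygen-bound form and back (or give up that now acidic hydrogen to pivalate) before the pyranone double bond is restored and zerovalent palladium departs, to be returned to the divalent state by two equivalents of AgOAc. The closest known reaction type is the Fujiwara–Moritani-type dehydrogenative C2 arylation of chromones with simple arenes under this same Pd(OAc)2/AgOAc/CsOPiv/PivOH system, here transferred to a 3-methoxychromone and a 1,2-dioxygenated arene. No ring is closed and no stereocentre is created. Two site selectivities are needed: on 7 the C3 methoxy group leaves C2–H as the sole C–H of ring C, and the carbonyl-deactivated ring A, present in small amount beside the large excess of 9, should not compete for palladation; on 9 the methoxy group is the stronger donor and sends the metal to its para carbon (C5 of 9, the future C1'), the same site at which guaiacol esters are halogenated, while both ortho positions are crowded and the carbon para to the weakly donating pivaloyloxy group is less electron-rich. The pivalate also keeps the phenol safe from oxidation by AgOAc, and any acyl exchange with the pivalate medium is degenerate.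

Step 5
Reactants: 10 diplotrin B 3'-O-pivalate
Product: 11 diplotrin B, 2-(3-hydroxy-4-methoxyphenyl)-3,7,8-trimethoxy-4H-chromen-4-one
Conditions: K2CO3 (30 mol %), MeOH–THF, 40 °C; then aq. NH4Cl
Reagents that add atoms: none
Why: Base-catalysed transesterification works even on the hindered acyl group because the aryloxide is a good leaving group, while the four methyl ethers and the fully substituted pyranone are inert to methoxide at this temperature.

Compound list
1 | 1,2,3-trimethoxybenzene | COc1cccc(OC)c1OC | starting material
2 | methoxyacetyl chloride | COCC(=O)Cl | starting material
3 | 2-methoxy-1-(2,3,4-trimethoxyphenyl)ethanone (formed and consumed in the flask of step 1) | COCC(=O)c1ccc(OC)c(OC)c1OC | intermediate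
4 | 1-(2-hydroxy-3,4-dimethoxyphenyl)-2-methoxyethanone | COCC(=O)c1ccc(OC)c(OC)c1O | intermediate
5 | N,N-dimethylformamide dimethyl acetal | COC(OC)N(C)C | starting material
6 | (Z)-3-(dimethylamino)-1-(2-hydroxy-3,4-dimethoxyphenyl)-2-methoxyprop-2-en-1-one (amino group trans to the carbonyl; geometry is lost on ring closure; carried on crude in step 2) | CO/C(=C\N(C)C)C(=O)c1ccc(OC)c(OC)c1O | intermediate
7 | 3,7,8-trimethoxy-4H-chromen-4-one | COc1coc2c(OC)c(OC)ccc2c1=O | intermediate
8 | guaiacol (2-methoxyphenol) | COc1ccccc1O | starting material
9 | 2-methoxyphenyl pivalate | COc1ccccc1OC(=O)C(C)(C)C | intermediate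
10 | 2-methoxy-5-(3,7,8-trimethoxy-4-oxo-4H-chromen-2-yl)phenyl pivalate | COc1ccc(-c2oc3c(OC)c(OC)ccc3c(=O)c2OC)cc1OC(=O)C(C)(C)C | intermediate
11 | diplotrin B (3'-hydroxy-3,4',7,8-tetramethoxyflavone) | COc1ccc(-c2oc3c(OC)c(OC)ccc3c(=O)c2OC)cc1O | target

Total step count: 5
Longest linear sequence: 4 (steps 1, 2, 4, 5)

Steps most likely to fail

**Step 4.** Several processes could undermine the coupling:
- Palladation of 9 may spread over the two unhindered carbons, para to methoxy and para to pivaloyloxy.
- Insertion into C2=C3 may be slowed by the donor character and bulk of the C3 methoxy group.
- If the coupling depends on metalation of the chromone itself, only the less nucleophilic C2 is on offer.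
- Pivalic acid may protonate the palladium enolate before the double bond is restored.
- Oxidative dimerisation of 9 may consume the silver salt.

The fallback gives up the twofold C–H mode and joins two pre-functionalised partners by Negishi cross-coupling. It sets out from 9 and 7. NBS in MeCN at 0 °C to rt brominates 9 para to its methoxy group to give 5-bromo-2-methoxyphenyl pivalate F1. Separately, 7 is deprotonated at its only ring C hydrogen with TMPZnCl·LiCl in THF at 25 °C to give (3,7,8-trimethoxy-4-oxo-4H-chromen-2-yl)zinc chloride F2. This is coupled without isolation with the bromide under Pd(OAc)2/SPhos at 50 °C. The fallback comes back to the route at 10.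

**Step 1.** The acyl chloride–AlCl3 complex may ionise and lose carbon monoxide, so that a methoxymethyl cation alkylates the arene instead of acylation taking place. Prolonged Lewis acid contact may also strip the C3 aryl ether or the side-chain ether. The fallback replaces the electrophilic acylation by a carbanion route and separates the two events. It sets out from 1, which is lithiated ortho to a flanking methoxy group with n-BuLi/TMEDA in THF at 0 °C to give 2,3,4-trimethoxyphenyllithium F3. Addition to commercial N,2-dimethoxy-N-methylacetamide at −78 °C and an aq. HCl quench should give ketone 3, now isolated. BCl3 (1.1 equiv) in CH2Cl2 from −78 °C to 0 °C then removes only the methyl ether chelated to the carbonyl. The fallback comes back to the route at 4.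

**Step 2.** Condensation at the hindered, less acidic methoxy-bearing CH2 may be slow. At the temperature it then needs, O-methylation of the phenol by the formamide acetal would block ring closure. The fallback brings in C2 by an enolate formylation of the Claisen type. It sets out from 4, which is treated with NaH (3 equiv) and ethyl formate in THF at 0 °C to rt. After an aq. HCl quench this should give the cyclic hemiacetal 2-hydroxy-3,7,8-trimethoxychroman-4-one F4 as a mixture of diastereomers. Warming in AcOH with a catalytic amount of conc. HCl dehydrates it. The fallback comes back to the route at 7.

Further compounds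
F1 | step 4 | 5-bromo-2-methoxyphenyl pivalate | COc1ccc(Br)cc1OC(=O)C(C)(C)C
F2 | step 4 | (3,7,8-trimethoxy-4-oxo-4H-chromen-2-yl)zinc chloride | COc1c([Zn]Cl)oc2c(OC)c(OC)ccc2c1=O
F3 | step 1 | 2,3,4-trimethoxyphenyllithium | [Li]c1ccc(OC)c(OC)c1OC
F4 | step 2 | 2-hydroxy-3,7,8-trimethoxychroman-4-one (mixture of diastereomers) | COC1C(O)Oc2c(OC)c(OC)ccc2C1=O
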